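## The problem

Kuwanon T (17) is a flavone. Ring A carries hydroxyls at C5 and C7, ring C carries a prenyl group at C3 (C1''–C3''), and ring B, attached through C2–C1', carries hydroxyls at C2' and C4' with a second prenyl group between them at C3'. The molecule has no stereocentre, so the task is one of regiochemistry and functional-group tolerance, not of spatial control. C2 and C3 are both fully substituted and crowded. This is where the classical diketone cyclisation followed by C3-alkylation is weakest, because O- competes with C-prenylation and over-alkylation is hard to stop. Both trisubstituted alkenes lie next to phenols: strong protic or Lewis acids close them to 2,2-dimethylchromans, and they do not survive hydrogenolysis or boron tribromide. The four phenols therefore need one protecting group that tolerates organolithiums, palladium, phosphines and a carbene, and that comes off under mild conditions at the end. The enabling feature is the C3–C4 bond, which joins the acyl carbon of ring A to a carbon that bears both C2 and the prenyl carbon C1''. The 3-prenyl-4-pyranone is a tautomer of a flavanone with a C3=C1'' dienylidene, and that dienone is the hydroacylation product of a C3≡C1'' alkyne that carries the isobutenyl unit C2''=C3'' and hangs from the ring A oxygen O1 through C2. A ring A aldehyde tethered to such an enyne therefore contains every atom of the protected target at the correct oxidation level.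

## Retrosynthesis

**17 to 16 (four O–CH2 bonds).** The phenols are unmasked last from the tetrakis(methoxymethyl) ether 16. Methoxymethyl is preferred over benzyl (hydrogenolysis would reduce the prenyl groups), methyl (boron halides would cyclise them) and acyl groups (incompatible with organolithiums). It also directs both ortho-lithiations used to build ring B. The forward step must be acidic enough to cleave four acetals but too mild to cyclise a prenyl group onto a liberated phenol.

**16 to 15 (no skeletal bond; hydrogen moved from C1'' back to C2).** Flavone 16 is the aromatic-pyranone tautomer of the racemic (E)-3-(3-methylbut-2-enylidene)flavanone 15. Writing the prenyl group as a dienylidene costs nothing in oxidation level and exposes a C3=C1'' alkene that an alkyne addition can create. The forward step is a base-mediated 1,3-prototropic shift. It has to deliver the proton to C1'', the central carbon of the delocalised anion, and not to the terminal carbon C3''.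

**15 to 14 (C3–C4, the strategic cut).** Cutting C3–C4 by acyl-anion umpolung leads to the racemic aldehyde 14, in which ring A keeps its formyl carbon and the future C3 is the proximal carbon of a tethered enyne. The neighbouring cuts were weighed against it. Breaking C2–C3 (aldol or diketone logic) leaves the C3 prenyl group to be added by alkylation of an ambident nucleophile. Breaking O1–C8a or C4–C4a requires a pre-functionalised phloroglucinol electrophile. The C3–C4 cut uses ring A in the oxidation state of a commercial aldehyde, takes the C3 substituent from the alkyne terminus, and is an isomerisation, so no reagent atoms are wasted. It simplifies the target by one ring and gives an open-chain ether of two benzenoid halves. The forward reaction must add the acyl unit and hydrogen syn across an unactivated alkyne in the 6-exo-dig sense, from a hindered 2,6-dioxygenated aldehyde.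

**14 to 11 and 13 (O1–C2).** The aryl ether bond is cut to give the racemic enynol 11 and the phenol 13. This is the most convergent cut: it divides 14 into halves of similar size, and each half comes from one commercial aromatic. A Mitsunobu etherification is asked for, because the corresponding secondary, benzylic, propargylic halide would be too labile for a Williamson reaction and ring A is too electron-rich for nucleophilic aromatic substitution. Substitution must occur at the carbinol carbon and not at the remote alkyne terminus.

**11 to 9 and 10, and 9 to 7 and 8 (C1''–C2'', then C2–C3).** The sp–sp2 bond of the enyne is cut to the terminal alkynol 9 and 1-bromo-2-methylprop-1-ene (10), a Sonogashira coupling that tolerates the free alcohol. The carbinol–alkyne bond is cut to aldehyde 7 and ethynylmagnesium bromide (8). This order is preferred over adding a preformed enynyl anion, whose volatile parent enyne would have to be made separately. It is also preferred over coupling after etherification, where a copper acetylide next to a good aryloxide leaving group could ionise.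

**7 to 5, 5 to 2 and 3, 2 to 1 (C1'–CHO and C3'–C1''').** Both carbon substituents of ring B are introduced by directed ortho-metalation of the resorcinol bis(methoxymethyl) ether 2. The position between the two acetals is lithiated first and prenylated with prenyl bromide (3) to give 5. The only remaining ortho position is then lithiated and formylated to give 7. Electrophilic prenylation or formylation of free resorcinol derivatives gives regioisomer mixtures, whereas the two lithiations are fixed by the directing groups. The formyl carbon of 7 becomes C2.

**13 to 12 (two O–CH2 bonds).** Phenol 13 is the bis(methoxymethyl) ether of 2,4,6-trihydroxybenzaldehyde (12). The third hydroxyl is hydrogen-bonded to the formyl group and remains free. It is the hydroxyl needed as the nucleophile for the ether bond.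

## Roads not taken

**Alternative 1:** Both prenyl groups are cut at their CH2–CH= bonds. In the forward direction a bis(bromomethyl)flavone tetraacetate A2 would be coupled twice with 2-methylprop-1-enylboronic acid pinacol ester A3 under Pd(PPh3)4 and anhydrous K3PO4 to give kuwanon T tetraacetate A1.
- Merits: the acid-sensitive alkenes appear only in the last carbon–carbon bond-forming step, and the acetates of A1 come off by mild methanolysis. This is gentler than the acidic unmasking of 16, and in this respect the route is better than the chosen one.
- Weak points: A2 requires bromination of two different methyl groups on a polyacetoxylated flavone. Its 3-bromomethylchromone unit is an allylic electrophile open to attack at C2 with ring opening. Any acetate lost under the basic coupling conditions gives a phenoxide ortho to a bromomethyl group and hence a quinone methide. Two sp3–sp2 couplings must both succeed on one molecule.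
- Comparison: the chosen plan is longer at the end and has the harsher deprotection. Against this it has no halomethyl intermediates and forms the C3 side chain and ring C in one catalytic isomerisation.

**Alternative 2:** Ring A is disconnected at C5–C6, C7–C8 and C4a–C5. A pyranonylacetyl chloride A5 would be converted by triethylamine into a ketene, which adds (triisopropylsilyloxy)ethyne A6. The resulting cyclobutenone opens to a dienylketene that closes onto the pyranone and aromatises to the 7-silyl ether A4, with the 5-hydroxyl free and rings B and C already protected.
- Merits: three bonds and a benzene ring are formed in one operation, and the 5- and 7-oxygens emerge differentiated. It builds more complexity per step than the chosen hydroacylation, which forms one bond.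
- Weak points: the difficulty is moved into A5, a fully substituted 4-pyranone that already carries the crowded aryl group and both prenyl groups and has no short synthesis. The ketene is generated beside two nucleophilic alkenes. A6 is a sensitive reagent.
- Comparison: the chosen route forms fewer bonds in its key step, but its precursor 14 comes in a few conventional steps from two commercial aromatics.

**Alternative 3:** Ring C is cut at O1–C8a and C4–C4a. A 3,5-bis(methoxymethoxy)benzyne released by CsF from the silyl triflate A8 would be trapped by the aroyl(prenyl)ketene released on heating the dioxinone A9. This gives kuwanon T tetrakis(methoxymethyl) ether A7, which is the same compound as 16.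
- Merits: two bonds and ring C form at once, the flavone oxidation level is reached directly without the isomerisation step, and the alkoxy group of the aryne directs the ketone oxygen to the distal aryne carbon, which is the required orientation. In convergence and endgame length it is at least as good as the chosen plan.
- Weak points: two short-lived intermediates are generated by different triggers, fluoride at ambient temperature and thermolysis near 100 °C, and must meet before the acylketene dimerises or the aryne undergoes an ene reaction with one of the prenyl groups. A8 and the tetrasubstituted A9 each need several steps.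
- Comparison: the chosen plan pays one extra step and a transient stereocentre. In return its key step is a single unimolecular, catalytic event under weak base with no high-energy intermediates.

Key step: step 8

Remark: kuwanon T has no stereocentre. The carbinol or C2 centre of 9, 11, 14 and 15 is transient, so these compounds are carried as racemates. The thiazolium precatalyst of step 8 is a known salt that contributes no atoms.

## Route

Step 1
Reactants: 1 resorcinol
Product: 2 1,3-bis(methoxymethoxy)benzene
Conditions: MOMCl (2.5 equiv), i-Pr2NEt, CH2Cl2, 0 °C → rt
Reagents that add atoms: chloromethyl methyl ether, COCCl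
Why: Standard O-alkylation of both phenols with an α-chloro ether and an amine base; the acetals are the directing groups for the two lithiations that follow.

Step 2
Reactants: 2 1,3-bis(methoxymethoxy)benzene; 3 prenyl bromide (1-bromo-3-methylbut-2-ene)
Product: 5 1,3-bis(methoxymethoxy)-2-(3-methylbut-2-en-1-yl)benzene, via 2,6-bis(methoxymethoxy)phenyllithium 4 (not isolated)
Conditions: n-BuLi, THF, 0 °C → rt; CuI (10 mol%), 3, −20 °C → rt
Reagents that add atoms: none
Why: Directed ortho-metalation occurs at the position flanked by both acetals, the most acidic ring hydrogen; copper-catalysed allylation of the aryllithium at the primary carbon of the allylic bromide gives the linear prenyl group.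

Step 3
Reactants: 5 1,3-bis(methoxymethoxy)-2-(3-methylbut-2-en-1-yl)benzene
Product: 7 2,4-bis(methoxymethoxy)-3-(3-methylbut-2-en-1-yl)benzaldehyde, via 2,4-bis(methoxymethoxy)-3-(3-methylbut-2-en-1-yl)phenyllithium 6 (not isolated)
Conditions: n-BuLi, TMEDA, THF, −20 → 0 °C; DMF, 0 °C → rt; H2O
Reagents that add atoms: N,N-dimethylformamide, CN(C)C=O
Why: Second directed ortho-metalation at the only remaining position ortho to an acetal (the two are equivalent by symmetry), followed by formylation with a formamide; low temperature and the diamine favour ring over lateral metalation.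

Step 4
Reactants: 7 2,4-bis(methoxymethoxy)-3-(3-methylbut-2-en-1-yl)benzaldehyde; 8 ethynylmagnesium bromide
Product: 9 rac-1-[2,4-bis(methoxymethoxy)-3-(3-methylbut-2-en-1-yl)phenyl]prop-2-yn-1-ol
Conditions: 8 (0.5 M in THF), THF, 0 °C → rt; H2O
Reagents that add atoms: none
Why: Grignard addition of an alkynyl nucleophile to an aryl aldehyde; the new carbinol centre is formed as a racemate, which is sufficient because it is erased in step 9.

Step 5
Reactants: 9 rac-1-[2,4-bis(methoxymethoxy)-3-(3-methylbut-2-en-1-yl)phenyl]prop-2-yn-1-ol; 10 1-bromo-2-methylprop-1-ene
Product: 11 rac-1-[2,4-bis(methoxymethoxy)-3-(3-methylbut-2-en-1-yl)phenyl]-5-methylhex-4-en-2-yn-1-ol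
Conditions: Pd(PPh3)4 (5 mol%), CuI (10 mol%), Et3N, THF, degassed, 40 °C
Reagents that add atoms: none
Why: Sonogashira coupling of a terminal alkyne with a vinyl bromide; free propargylic alcohols are routine substrates, and the hydroxyl is too poor a leaving group for the copper acetylide to ionise.

Step 6
Reactants: 12 2,4,6-trihydroxybenzaldehyde
Product: 13 2-hydroxy-4,6-bis(methoxymethoxy)benzaldehyde
Conditions: MOMCl (2.2 equiv), i-Pr2NEt, CH2Cl2, 0 °C
Reagents that add atoms: chloromethyl methyl ether, COCCl
Why: Selective O-alkylation: the para hydroxyl and one ortho hydroxyl react, and the remaining ortho hydroxyl is deactivated by its hydrogen bond to the formyl group and stays free with a limited amount of reagent.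

Step 7
Reactants: 11 rac-1-[2,4-bis(methoxymethoxy)-3-(3-methylbut-2-en-1-yl)phenyl]-5-methylhex-4-en-2-yn-1-ol; 13 2-hydroxy-4,6-bis(methoxymethoxy)benzaldehyde
Product: 14 rac-2-({1-[2,4-bis(methoxymethoxy)-3-(3-methylbut-2-en-1-yl)phenyl]-5-methylhex-4-en-2-yn-1-yl}oxy)-4,6-bis(methoxymethoxy)benzaldehyde
Conditions: PPh3, DIAD (slow addition), THF, 0 °C → rt
Reagents that add atoms: none
Why: Mitsunobu etherification of a secondary propargylic alcohol with a phenol made acidic by its ortho formyl group; whether the displacement is direct or runs through an ion pair, capture at the carbinol carbon gives the conjugated enyne ether, and the stereochemical outcome is irrelevant in the racemic series.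

Step 8
Reactants: 14 rac-2-({1-[2,4-bis(methoxymethoxy)-3-(3-methylbut-2-en-1-yl)phenyl]-5-methylhex-4-en-2-yn-1-yl}oxy)-4,6-bis(methoxymethoxy)benzaldehyde
Product: 15 rac-(E)-2-[2,4-bis(methoxymethoxy)-3-(3-methylbut-2-en-1-yl)phenyl]-5,7-bis(methoxymethoxy)-3-(3-methylbut-2-en-1-ylidene)-2,3-dihydro-4H-chromen-4-one
Conditions: 3-(2,4,6-trimethylphenyl)-5,6,7,8-tetrahydro-4H-cyclohepta[d][1,3]thiazol-3-ium perchlorate (10 mol%), K2CO3 (20 mol%), THF, 70 °C
Reagents that add atoms: none
Why: K2CO3 frees the thiazolylidene, which adds to the aldehyde of 14, and proton transfer gives the nucleophilic enaminol (Breslow intermediate). Its carbon attacks the proximal alkyne carbon C3 while the hydroxyl proton passes to the distal carbon C1'' in a concerted, asynchronous Conia-ene-like transition state, and the resulting alkoxide expels the carbene to give the ketone. The closest known reaction type is the carbene-catalysed intramolecular hydroacylation of unactivated alkynes in 2-(propargyloxy)benzaldehydes to 3-alkylidenechroman-4-ones; the isobutenyl group on the alkyne and the aryl group on the tether carbon are the only extensions. Ring C closes in the 6-exo-dig mode through the new C3–C4 bond. No stereocentre is created (C2 is already present and racemic), and the E geometry of C3=C1'' follows from syn delivery of acyl carbon and hydrogen. The step needs hydroacylation to outrun benzoin and Stetter pathways and base-induced propargyl-to-allenyl isomerisation: the O1–C2 tether holds the alkyne next to the acyl anion equivalent, the two ortho oxygen substituents suppress intermolecular benzoin coupling, the α,β-disubstituted product enone is a poor Stetter acceptor, and only a catalytic amount of a weak heterogeneous base is present. A thiazolylidene has a single flanking N-substituent and so can still reach the hindered, electron-rich aldehyde.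

Step 9
Reactants: 15 rac-(E)-2-[2,4-bis(methoxymethoxy)-3-(3-methylbut-2-en-1-yl)phenyl]-5,7-bis(methoxymethoxy)-3-(3-methylbut-2-en-1-ylidene)-2,3-dihydro-4H-chromen-4-one
Product: 16 2-[2,4-bis(methoxymethoxy)-3-(3-methylbut-2-en-1-yl)phenyl]-5,7-bis(methoxymethoxy)-3-(3-methylbut-2-en-1-yl)-4H-chromen-4-one
Conditions: DBU (1 equiv), THF, rt → 50 °C
Reagents that add atoms: none
Why: Base-mediated 1,3-prototropic isomerisation of a 3-alkylideneflavanone to the 3-alkylflavone: the C2 hydrogen is benzylic, α to oxygen and part of a pentadienyl system, and reprotonation at the central carbon C1'' is kinetically preferred and gives the aromatic 4-pyranone with an isolated trisubstituted alkene; the C2 stereocentre disappears.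

Step 10
Reactants: 16 2-[2,4-bis(methoxymethoxy)-3-(3-methylbut-2-en-1-yl)phenyl]-5,7-bis(methoxymethoxy)-3-(3-methylbut-2-en-1-yl)-4H-chromen-4-one
Product: 17 kuwanon T
Conditions: HCl (1.25 M in MeOH), THF, rt → 40 °C, stopped at full conversion
Reagents that add atoms: none
Why: Acid-catalysed transacetalisation of aryl methoxymethyl ethers to methanol, standard for prenylated flavonoids; dilute acid at moderate temperature should cleave the four acetals (the chelated C5 ether first) faster than a prenyl group is protonated.

## Compound list

1 | resorcinol (benzene-1,3-diol) | Oc1cccc(O)c1 | starting material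
2 | 1,3-bis(methoxymethoxy)benzene | COCOc1cccc(OCOC)c1 | intermediate
3 | prenyl bromide (1-bromo-3-methylbut-2-ene) | CC(C)=CCBr | starting material
4 | 2,6-bis(methoxymethoxy)phenyllithium (not isolated) | [Li]c1c(OCOC)cccc1OCOC | intermediate
5 | 1,3-bis(methoxymethoxy)-2-(3-methylbut-2-en-1-yl)benzene | COCOc1cccc(OCOC)c1CC=C(C)C | intermediate
6 | 2,4-bis(methoxymethoxy)-3-(3-methylbut-2-en-1-yl)phenyllithium (not isolated) | [Li]c1ccc(OCOC)c(CC=C(C)C)c1OCOC | intermediate
7 | 2,4-bis(methoxymethoxy)-3-(3-methylbut-2-en-1-yl)benzaldehyde | O=Cc1ccc(OCOC)c(CC=C(C)C)c1OCOC | intermediate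
8 | ethynylmagnesium bromide | C#C[Mg]Br | starting material
9 | rac-1-[2,4-bis(methoxymethoxy)-3-(3-methylbut-2-en-1-yl)phenyl]prop-2-yn-1-ol | OC(C#C)c1ccc(OCOC)c(CC=C(C)C)c1OCOC | intermediate
10 | 1-bromo-2-methylprop-1-ene | CC(C)=CBr | starting material
11 | rac-1-[2,4-bis(methoxymethoxy)-3-(3-methylbut-2-en-1-yl)phenyl]-5-methylhex-4-en-2-yn-1-ol | OC(C#CC=C(C)C)c1ccc(OCOC)c(CC=C(C)C)c1OCOC | intermediate
12 | 2,4,6-trihydroxybenzaldehyde | O=Cc1c(O)cc(O)cc1O | starting material
13 | 2-hydroxy-4,6-bis(methoxymethoxy)benzaldehyde | O=Cc1c(O)cc(OCOC)cc1OCOC | intermediate
14 | rac-2-({1-[2,4-bis(methoxymethoxy)-3-(3-methylbut-2-en-1-yl)phenyl]-5-methylhex-4-en-2-yn-1-yl}oxy)-4,6-bis(methoxymethoxy)benzaldehyde | O=Cc1c(OCOC)cc(OCOC)cc1OC(C#CC=C(C)C)c1ccc(OCOC)c(CC=C(C)C)c1OCOC | intermediate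
15 | rac-(E)-2-[2,4-bis(methoxymethoxy)-3-(3-methylbut-2-en-1-yl)phenyl]-5,7-bis(methoxymethoxy)-3-(3-methylbut-2-en-1-ylidene)-2,3-dihydro-4H-chromen-4-one | O=C1/C(=C/C=C(C)C)C(c2ccc(OCOC)c(CC=C(C)C)c2OCOC)Oc2cc(OCOC)cc(OCOC)c12 | intermediate
16 | 2-[2,4-bis(methoxymethoxy)-3-(3-methylbut-2-en-1-yl)phenyl]-5,7-bis(methoxymethoxy)-3-(3-methylbut-2-en-1-yl)-4H-chromen-4-one (kuwanon T tetrakis(methoxymethyl) ether) | COCOc1cc(OCOC)c2c(=O)c(CC=C(C)C)c(-c3ccc(OCOC)c(CC=C(C)C)c3OCOC)oc2c1 | intermediate
17 | kuwanon T | CC(C)=CCc1c(O)ccc(-c2oc3cc(O)cc(O)c3c(=O)c2CC=C(C)C)c1O | target

## Step count and risks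

Total: 10 steps. Longest linear sequence: 9 steps from resorcinol (steps 1–5 and 7–10). Step 6 is a one-step side branch.

**Step 8 (key step).** The most likely failure is slow formation of the Breslow intermediate at the aldehyde, which is blocked on both ortho positions and strongly electron-rich. Two side processes could then take over: base-induced propargyl-to-allenyl isomerisation of the tether, whose hydrogen is benzylic, propargylic and α to oxygen, or a thermal 1,5-hydrogen shift in the product that would move the alkene to the wrong position.
- Fallback, from 14 to 15: nickel-catalysed reductive ynal cyclisation (Ni(cod)2, PBu3, Et3SiH, THF) forms the same C3–C4 bond with syn delivery of hydrogen. It gives the 4-(triethylsilyloxy)-3-(3-methylbut-2-enylidene)flavan F1 as a mixture of C2/C4 diastereomers.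
- Fluoride (TBAF, THF, 0 °C) frees the 3-(3-methylbut-2-enylidene)flavan-4-ol F2.
- MnO2 in CH2Cl2 oxidises this allylic, benzylic alcohol and the route is rejoined at 15.

**Step 7 (Mitsunobu etherification).** The activated alcohol is stabilised as a cation by the dialkoxyaryl group and the enyne. Ionisation of the alkoxyphosphonium salt could be followed by capture at the alkyne terminus (allenyl ether), by the hydrazide, or by carbon of the phenol.
- Fallback, from 9 to 14: acetylation (Ac2O, Et3N, DMAP, CH2Cl2) gives the propargylic acetate F3.
- Copper-catalysed propargylic etherification with phenol 13 (Cu(MeCN)4PF6, 2,6-bis(4,4-dimethyl-2-oxazolin-2-yl)pyridine, i-Pr2NEt, toluene, 0 °C) proceeds through a copper allenylidene that is attacked only at the propargylic carbon. It gives the terminal-alkyne ether F4.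
- Copper-free Sonogashira coupling of F4 with 10 (PdCl2(MeCN)2, XPhos, Cs2CO3, MeCN, 60 °C) returns to 14.

**Step 10 (deprotection).** Acid-catalysed cyclisation of a prenyl group onto a neighbouring freed phenol (chroman formation at ring B) or addition of methanol to an alkene could compete with the slower acetal cleavages.
- Fallback, from 16 to 17: silyl transfer with Et3SiOTf and 2,2'-bipyridyl in CH2Cl2 at 0 °C converts the aryl methoxymethyl ethers directly into kuwanon T tetrakis(triethylsilyl) ether F5 without a protic acid.
- Buffered fluoride (TBAF/AcOH, THF, 0 °C) then releases 17.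

**Step 9 (isomerisation).** Reprotonation of the delocalised anion at the terminal carbon C3'' would give the conjugated 3-(3-methylbut-1-enyl) isomer. Nucleophilic addition of the base to the dienone with opening of ring C is a second possibility.
- Fallback, from 15 to 16: a metal hydride catalyst is used in place of a base (RuHCl(CO)(PPh3)3, toluene, 60 °C). Hydrometalation of the enone places hydrogen on C1'' by mechanism, and β-hydride elimination of the C2 hydrogen gives 16 without a carbanion. The prenyl alkenes, being trisubstituted, should be left alone. No new compound is involved.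

## Further compounds

F1 | step 8 | rac-(E)-2-[2,4-bis(methoxymethoxy)-3-(3-methylbut-2-en-1-yl)phenyl]-5,7-bis(methoxymethoxy)-3-(3-methylbut-2-en-1-ylidene)-4-(triethylsilyloxy)chroman, mixture of C2/C4 diastereomers | CC[Si](CC)(CC)OC1/C(=C/C=C(C)C)C(c2ccc(OCOC)c(CC=C(C)C)c2OCOC)Oc2cc(OCOC)cc(OCOC)c12
F2 | step 8 | rac-(Z)-2-[2,4-bis(methoxymethoxy)-3-(3-methylbut-2-en-1-yl)phenyl]-5,7-bis(methoxymethoxy)-3-(3-methylbut-2-en-1-ylidene)chroman-4-ol, mixture of C2/C4 diastereomers (same alkene geometry as 15; the descriptor changes with the priorities) | OC1/C(=C/C=C(C)C)C(c2ccc(OCOC)c(CC=C(C)C)c2OCOC)Oc2cc(OCOC)cc(OCOC)c12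
F3 | step 7 | rac-1-[2,4-bis(methoxymethoxy)-3-(3-methylbut-2-en-1-yl)phenyl]prop-2-yn-1-yl acetate | CC(=O)OC(C#C)c1ccc(OCOC)c(CC=C(C)C)c1OCOC
F4 | step 7 | rac-2-({1-[2,4-bis(methoxymethoxy)-3-(3-methylbut-2-en-1-yl)phenyl]prop-2-yn-1-yl}oxy)-4,6-bis(methoxymethoxy)benzaldehyde | O=Cc1c(OCOC)cc(OCOC)cc1OC(C#C)c1ccc(OCOC)c(CC=C(C)C)c1OCOC
F5 | step 10 | kuwanon T tetrakis(triethylsilyl) ether | CC[Si](CC)(CC)Oc1cc(O[Si](CC)(CC)CC)c2c(=O)c(CC=C(C)C)c(-c3ccc(O[Si](CC)(CC)CC)c(CC=C(C)C)c3O[Si](CC)(CC)CC)oc2c1
F0 | step 9 | none | none
A1 | alternative 1 | kuwanon T tetraacetate | CC(=O)Oc1cc(OC(C)=O)c2c(=O)c(CC=C(C)C)c(-c3ccc(OC(C)=O)c(CC=C(C)C)c3OC(C)=O)oc2c1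
A2 | alternative 1 | 5,7-diacetoxy-3-(bromomethyl)-2-[2,4-diacetoxy-3-(bromomethyl)phenyl]-4H-chromen-4-one | CC(=O)Oc1cc(OC(C)=O)c2c(=O)c(CBr)c(-c3ccc(OC(C)=O)c(CBr)c3OC(C)=O)oc2c1
A3 | alternative 1 | 2-methylprop-1-enylboronic acid pinacol ester | CC(C)=CB1OC(C)(C)C(C)(C)O1
A4 | alternative 2 | kuwanon T 2',4'-bis(methoxymethyl) 7-triisopropylsilyl ether | CC(C)[Si](Oc1cc(O)c2c(=O)c(CC=C(C)C)c(-c3ccc(OCOC)c(CC=C(C)C)c3OCOC)oc2c1)(C(C)C)C(C)C
A5 | alternative 2 | 2-{6-[2,4-bis(methoxymethoxy)-3-(3-methylbut-2-en-1-yl)phenyl]-5-(3-methylbut-2-en-1-yl)-4-oxo-4H-pyran-2-yl}acetyl chloride | O=C(Cl)Cc1cc(=O)c(CC=C(C)C)c(-c2ccc(OCOC)c(CC=C(C)C)c2OCOC)o1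
A6 | alternative 2 | (triisopropylsilyloxy)ethyne | C#CO[Si](C(C)C)(C(C)C)C(C)C
A7 | alternative 3 | kuwanon T tetrakis(methoxymethyl) ether (identical with 16) | COCOc1cc(OCOC)c2c(=O)c(CC=C(C)C)c(-c3ccc(OCOC)c(CC=C(C)C)c3OCOC)oc2c1
A8 | alternative 3 | 3,5-bis(methoxymethoxy)-2-(trimethylsilyl)phenyl trifluoromethanesulfonate | FC(F)(F)S(=O)(=O)Oc1cc(OCOC)cc(OCOC)c1[Si](C)(C)C
A9 | alternative 3 | 6-[2,4-bis(methoxymethoxy)-3-(3-methylbut-2-en-1-yl)phenyl]-2,2-dimethyl-5-(3-methylbut-2-en-1-yl)-4H-1,3-dioxin-4-one | CC1(C)OC(=O)C(CC=C(C)C)=C(c2ccc(OCOC)c(CC=C(C)C)c2OCOC)O1
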